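All runs stem from a simulated flask on assumed constants; noise was put on by code.

The slowness grew steeply with Z, a further species added to a flask where L passes to X and then to G, with catalysts Q and D and reagent E. With the other charges the same, noon still read 10 % of its L at 15.0 h, autumn 85 % and midnight 100 %.

all flasks: L 0.40 M; Q 28 mM; D 1.8 mM
- noon: E 0.42 M; Z 7.1 mM; run made earlier
- autumn: E 0.42 M; Z 28 mM; run made earlier
- midnight: E 0.42 M; Z 97 mM; run made earlier
- teal: E 0.420 M; Z 10 mM; time 15 h
- amber: E 0.420 M; Z 90 mM; time 15 h
- red: E 0.420 M; Z 30 mM; time 15 h

| run | time / h | L / % | X / % | G / % |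
|---|---|---|---|---|
| noon | 1.33 | 80 | 20 | 2 |
| noon | 2.50 | 67 | 30 | 2 |
| noon | 4.00 | 54 | 44 | 0 |
| noon | 8.00 | 31 | 64 | 3 |
| noon | 15.0 | 10 | 78 | 11 |
| autumn | 3.00 | 92 | 7 | 1 |
| autumn | 6.00 | 91 | 9 | 1 |
| autumn | 10.0 | 87 | 12 | 2 |
| autumn | 12.0 | 94 | 16 | 0 |
| autumn | 15.0 | 85 | 12 | 2 |
| midnight | 1.33 | 100 | 0 | 2 |
| midnight | 4.00 | 99 | 2 | 0 |
| midnight | 8.00 | 97 | 0 | 0 |
| midnight | 10.0 | 101 | 3 | 0 |
| midnight | 15.0 | 100 | 0 | 3 |

(each reading ± 2 percentage points)

- which of these there is most of at the end, counted by the L in it, teal (G / X / L)
- which of these there is most of at the end, counted by the L in it, amber (G / X / L)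
- which of these there is most of at the end, counted by the L in it, red (G / X / L)
- how much there is at the end of the one of these that leads, in percent of the L charged: teal
- how much there is at the end of the one of these that leads, in percent of the L charged: amber
- how much there is at the end of the one of these that leads, in percent of the L charged: red



Autumn, with 28 mM of Z against 28 mM of Q, read 92 % of L at 3.00 h and then crept, so I took each Z to remove one Q from work. In teal that leaves 18.0 mM of W, the Q charged less the Z charged, against 20.9 mM in noon, whose W turned over about 17.0 times. Noon's L fell as pseudo-first-order, so I let the logarithm of L go with W times time. At equal times, teal's fraction of L is then noon's raised to the power of teal's W over noon's W, which gave an estimate of 13.8 %.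

That bracketed X in teal. With no G at all, my estimate of L put X at 86.2 %, the upper bound. Teal has less W than noon, so taking G as high as noon's last reading put X at 75.2 %, the lower bound; both bounds are estimates and carry the scatter of noon's readings. Scaling noon's G by the same W ratio gave 9.47 % of G, and I committed to 76.8 % of X. Past zero W, the runs gave the bracket. Red has a little more Z than autumn and amber a little less than midnight, so I placed L in both between those two end readings, red near autumn's and amber near midnight's.

The forecast put X ahead in teal at 71 % (from 60 % to 79 %), L in amber at 100 % and L in red at 89 %, saying of teal: “Either way X leads”. Its teal centre stood below my lower bound.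

The flasks gave X at 76.1 % in teal, inside the bracket, L at 98.8 % in amber and L at 91.4 % in red.

    L + Q → Q + X (k = 7.00 M⁻¹ h⁻¹)
    Q + Z → J (k = 210 M⁻¹ h⁻¹)
    E + D + X → D + G (k = 16.0 M⁻² h⁻¹)

Amber kept 98.8 % of its L because Q and Z pass into J; with that step taken away, the same flask kept 5.29 %. W counts that step, and teal's 18.0 mM had given 13.8 % of L against the 14.9 % found. One more flask, like amber but with Z at 22.0 mM, has 6.00 mM of W, which gives 51.6 % of L, and that flask ended at 50.6 %.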